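Its constants are made up, and the outcome is calculated.

67.3% of saturation is where D stands when the dissolving of Q just feeds the coupling of D with X at the starting X, and I froze it there.

Q 20 mM; X 26.0 mM; time 2.5 h

    2 Q → Q2 (k1 = 0.00830 M⁻¹ h⁻¹)
    D.X ⇌ Z (K2 = 0.477, k2 = 0.185 h⁻¹)
    D + D.X → D.D.X (k3 = 14.7 M⁻¹ h⁻¹)
    Q ⇌ D, rate k4*(cs4 - [D]) while solid is left; crystals form when [D] > cs4 (cs4 = 5.1 mM, k4 = 6.16 h⁻¹)
    G ⇌ D.X, rate k5*(cs5 - [D.X]) while solid is left; crystals form when [D.X] > cs5 (cs5 = 6.4 mM, k5 = 83.5 h⁻¹)
    D + X → D.X (k6 = 115 M⁻¹ h⁻¹)

- in percentages every species weighs as the Q in it: one D.D.X or Q2 counts as two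
- for D.X the G are counted in
- where a step has two of a species, its rate is k times that concentration squared, and two are used at each turn
- as a solid, counted per litre of solution: Q, G
- at the start none of Q is in solution
- run time (flask): 2.5 h

1. the D.X and G together standing at 2.5 h, as a percentage of the Q charged
2. the change that raises the amount of D.X and G together at 2.5 h, in percent of the Q charged most ("none" if none brings more than 2 percentage points) (Thursday's / Tuesday's / Sunday's / Wednesday's / none)
3. amount of D.X and G together at 2.5 h, in percent of the Q charged, after Tuesday's

- Thursday's: doubling the solubility in step 5, all else as stated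
- Tuesday's: doubling the amount of X, all else as stated
- Sunday's: doubling the dissolution coefficient of step 5, all else as stated
- Wednesday's: doubling the dissolution coefficient of step 4, all else as stated

1. I set dissolving equal to coupling at the starting X, a steady state for D. That put D at 17.2% of the Q charged.

2. With D frozen, X falls pseudo-first-order. The time in which D at that level couples away half the free X, the frozen half-life of X, came to 1.76 h.

3. Floor, as an estimate and not a strict bound: over 2.5 h I reckoned X to fall to 37.3% of its own charge. One X goes per Q, so the coupled share came to 81.6% of the Q charged.

4. Ceiling: free X stays above 23.1% of its charge, so I held D under 89.9% of saturation. That put my ceiling on the coupled share at 95.2%, with no losses counted.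

5. Losses: with dissolved D.X taken at its solubility, I allowed 11.6% of the charge for Z and 5.39% for the D.X used up in D.D.X. Taken from the coupled share, these lowered my floor to 64.5%.

6. The forecast gave 72% (67% to 77%), above my floor and below my ceiling. It chose Tuesday's and put that flask at 87% (82% to 91%), holding that “the D + X coupling is the bottleneck”.

The flask gave 71.1%, above my floor, and Tuesday's brought most, 17 percentage points, reaching 87.6%. In the flask, the half-life of X by coupling read 1.7 h at 0.787 h, against the frozen 1.76 h, and free X read 36.1% of its charge at 2.50 h, against the frozen 37.3%. The neighbour flask with 80 mM of Q and the same X kept 72.3% of its Q and 34.8% of its X at 2.50 h. The same frozen half-life gives that neighbour a coupled share of 20.4% of its charge, and its D.X and G stood at 18.2%.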